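**Strategy.** The trans-2-aryl-3-(hydroxymethyl)-2,3-dihydrobenzofuran (ring A on C2, benzo ring B) is treated as a ring-contracted flavanone. Its C3–C3a bond and its CH2OH carbon correspond to C3, C4a and C4 of a chroman-4-one. Treating the (R)-6-bromo-8-methoxyflavanone, whose ring A is deactivated as a 4'-mesylate, with PhI(OAc)2 in acidic trimethyl orthoformate moves C4a from C4 to C3. This single operation contracts the pyranone to the furan ring, extrudes C4 as a methyl ester and sets C3 trans to C2. The bromide is then homologated to a benzylic bromide. Two enolate alkylations build the (3S,4S)-lactone and attach the ring C/ring D unit, which comes from an anti-aldol reaction.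

Key step: step 5

**Remarks before the steps**
- Labels: ring C is the phenol ring of the benzyl group on lactone C3. Ring D is the aryl group on the carbinol carbon C7''. C8'' carries ring C and the C9''H2OH group.
- Configuration read from the SMILES:
  - Dihydrobenzofuran: C2 R, C3 S (trans).
  - Lactone: C3 S, C4 S (trans, the mirror-image series of matairesinol).
  - Open chain: C7'' S, C8'' S. OH and ring C are anti in the zigzag drawing, so an anti-aldol is required.
- The flavanone (R) and the contracted ester (2R,3R) were checked against the target and agree with it. C3 changes its descriptor to S on ester reduction only because the CIP priorities change.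
- Design change: an aryl mesylate is cleaved by amide bases and by butyllithium. It is therefore kept only through the key step and the ester reduction, and is then replaced by a silyl ether.
- Assumption: the sense of induction in step 4 is taken from the facial preference of this catalyst with cyclic enones. The ligand antipode is equally available.

**Ring A/ring B part**

Step 1
Reactants: 1 1-(5-bromo-2-hydroxy-3-methoxyphenyl)ethanone; 2 N,N-dimethylformamide dimethyl acetal
Product: 4 6-bromo-8-methoxy-4H-chromen-4-one, via enaminone 3 (not isolated)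
Conditions: 2 (2 equiv), toluene, 100 °C; evaporate; conc. HCl, CH2Cl2, 40 °C
Reagents that add atoms: none
Why: Condensation of the methyl ketone with the amide acetal gives the enaminone, and acid-induced addition of the phenol with loss of dimethylamine is the standard chromone synthesis from 2-hydroxyacetophenones.

Step 2
Reactants: 5 2-methoxy-4-(4,4,5,5-tetramethyl-1,3,2-dioxaborolan-2-yl)phenol
Product: 6 2-methoxy-4-(4,4,5,5-tetramethyl-1,3,2-dioxaborolan-2-yl)phenyl methanesulfonate
Conditions: MsCl, Et3N, CH2Cl2, 0 °C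
Reagents that add atoms: methanesulfonyl chloride, CS(=O)(=O)Cl
Why: This is a phenol sulfonylation to which the pinacol boronate is inert, and it installs the electron-withdrawing group that ring A needs in step 5.

Step 3
Reactants: 6 pinacol boronate mesylate
Product: 7 [3-methoxy-4-(methylsulfonyloxy)phenyl]boronic acid
Conditions: NaIO4, NH4OAc, acetone/H2O, rt
Reagents that add atoms: water, O
Why: Periodate cleaves the released pinacol (glycol cleavage) and so drives the boronate hydrolysis to the free boronic acid, the form that transmetallates readily in step 4.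

Step 4
Reactants: 4 6-bromo-8-methoxy-4H-chromen-4-one; 7 arylboronic acid
Product: 8 (R)-6-bromo-8-methoxy-2-[3-methoxy-4-(methylsulfonyloxy)phenyl]chroman-4-one
Conditions: Pd(OCOCF3)2 (5 mol %), (S)-4-tert-butyl-2-(pyridin-2-yl)-4,5-dihydrooxazole (6 mol %), NH4PF6, H2O (5 equiv), ClCH2CH2Cl, 60 °C; recrystallise
Reagents that add atoms: none
Why: In this catalytic asymmetric conjugate addition of an arylboronic acid to a chromone, the cationic aryl complex of divalent palladium inserts C2=C3 on the face left open by the tert-butyl group and sets C2 as R, while the absence of zerovalent palladium in the cycle leaves the aryl bromide and the mesylate untouched.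

Step 5
Reactants: 8 (R)-flavanone
Product: 9 methyl (2R,3R)-5-bromo-7-methoxy-2-[3-methoxy-4-(methylsulfonyloxy)phenyl]-2,3-dihydrobenzofuran-3-carboxylate (trans)
Conditions: PhI(OAc)2 (1.2 equiv), conc. H2SO4, HC(OMe)3, 0 °C → rt
Reagents that add atoms: trimethyl orthoformate, COC(OC)OC
Why: Acid and orthoformate turn the C4 ketone into its methyl enol ether, trivalent iodine binds C3 on the face away from the C2 aryl group and methanol caps C4, giving a 4,4-dimethyl ketal with an equatorial C3–I bond. The C4–C4a bond lies antiperiplanar to C3–I and migrates to C3 as iodobenzene leaves (the oxidative 1,2-aryl shift known for flavanones and aryl alkyl ketones with PhI(OAc)2 or Tl(NO3)3 in orthoformate), and the dialkoxycarbenium ion left at C4 collapses to the methyl ester. The five-membered ring is thus closed by ring contraction, with C3–C3a forming through a bridged phenonium-like transition state while C4–C4a breaks, and not by an exo or endo cyclisation of an open chain. C3 is set by inversion at the carbon that held the equatorial iodine, so the existing C2 centre controls it and places the ester trans to ring A, and any cis ester can be equilibrated with DBU because trans is the more stable isomer. The step needs migration of the ring B carbon C4a in preference to the shift of ring A from C2 to C3 and to simple dehydrogenation. O1 ortho to C4a raises the migratory aptitude of ring B, while the mesylate lowers that of ring A and also disfavours ionisation or retro-oxa-Michael opening at C2, which protects the R centre.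

Step 6
Reactants: 9 trans ester
Product: 10 4-[(2R,3S)-5-bromo-3-(hydroxymethyl)-7-methoxy-2,3-dihydrobenzofuran-2-yl]-2-methoxyphenyl methanesulfonate
Conditions: i-Bu2AlH (3 equiv), CH2Cl2, −78 → 0 °C; aq. potassium sodium tartrate
Reagents that add atoms: none
Why: This low-temperature hydride reduction of the ester to the primary alcohol spares the aryl mesylate, the aryl bromide and both stereocentres, and it removes the acidity of C3–H.

Step 7
Reactants: 10 mesylate alcohol
Product: 11 4-[(2R,3S)-5-bromo-3-(hydroxymethyl)-7-methoxy-2,3-dihydrobenzofuran-2-yl]-2-methoxyphenol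
Conditions: 2 M NaOH, MeOH/THF, 50 °C; then 1 M HCl to pH 6
Reagents that add atoms: none
Why: The aryl sulfonate is hydrolysed at sulfur, and because C3 is no longer enolisable even a transient quinone-methide opening at C2 could only re-close to the trans isomer dictated by C3.

Step 8
Reactants: 11 phenol alcohol
Product: 12 (2R,3S)-5-bromo-7-methoxy-2-[3-methoxy-4-(triisopropylsilyloxy)phenyl]-3-[(triisopropylsilyloxy)methyl]-2,3-dihydrobenzofuran
Conditions: TIPSCl (2.5 equiv), imidazole, DMAP (cat.), DMF, rt → 40 °C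
Reagents that add atoms: triisopropylsilyl chloride, CC(C)[Si](Cl)(C(C)C)C(C)C
Why: Phenol and primary alcohol are silylated in one operation, and TIPS ethers tolerate butyllithium, borohydride and amide bases yet leave with fluoride at the end.

Step 9
Reactants: 12 bis-TIPS aryl bromide
Product: 14 {(2R,3S)-7-methoxy-2-[3-methoxy-4-(triisopropylsilyloxy)phenyl]-3-[(triisopropylsilyloxy)methyl]-2,3-dihydrobenzofuran-5-yl}methanol, via aldehyde 13 (not isolated)
Conditions: n-BuLi, THF, −78 °C; DMF; then MeOH, NaBH4, 0 °C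
Reagents that add atoms: N,N-dimethylformamide, CN(C)C=O
Why: Bromine–lithium exchange outruns any deprotonation at −78 °C, the aryllithium is formylated by DMF, and the released aldehyde is reduced by borohydride in the same flask.

Step 10
Reactants: 14 benzylic alcohol
Product: 15 (2R,3S)-5-(bromomethyl)-7-methoxy-2-[3-methoxy-4-(triisopropylsilyloxy)phenyl]-3-[(triisopropylsilyloxy)methyl]-2,3-dihydrobenzofuran
Conditions: CBr4, PPh3, CH2Cl2, 0 °C; used at once
Reagents that add atoms: tetrabromomethane, BrC(Br)(Br)Br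
Why: The Appel reaction converts the only free alcohol into the bromide under neutral conditions that do not touch the silyl ethers.

Step 11
Reactants: 16 (S)-4-benzyloxazolidin-2-one; 17 methyl 4-chloro-4-oxobutanoate
Product: 18 methyl 4-[(S)-4-benzyl-2-oxooxazolidin-3-yl]-4-oxobutanoate
Conditions: n-BuLi, THF, −78 °C; then 17, −78 → 0 °C
Reagents that add atoms: none
Why: The lithiated oxazolidinone is N-acylated by the acid chloride, which reacts far faster than the methyl ester.

Step 12
Reactants: 15 benzylic bromide; 18 succinyl imide (1.5 equiv)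
Product: 19 methyl (S)-4-[(S)-4-benzyl-2-oxooxazolidin-3-yl]-3-({(2R,3S)-7-methoxy-2-[3-methoxy-4-(triisopropylsilyloxy)phenyl]-3-[(triisopropylsilyloxy)methyl]-2,3-dihydrobenzofuran-5-yl}methyl)-4-oxobutanoate
Conditions: 18, NaN(SiMe3)2, THF, −78 °C; then 15, −78 → −30 °C
Reagents that add atoms: none
Why: In this Evans asymmetric alkylation the more acidic imide CH2 gives the chelated sodium Z-enolate, and the benzylic bromide attacks it on the face opposite the 4-benzyl group, which sets the future lactone C4 as S.

Step 13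
Reactants: 19 alkylated imide
Product: 21 (S)-4-({(2R,3S)-7-methoxy-2-[3-methoxy-4-(triisopropylsilyloxy)phenyl]-3-[(triisopropylsilyloxy)methyl]-2,3-dihydrobenzofuran-5-yl}methyl)dihydrofuran-2(3H)-one, via hydroxy ester 20 (not isolated)
Conditions: NaBH4, THF/H2O 4:1, 0 °C → rt; then PPTS (cat.), CH2Cl2, rt
Reagents that add atoms: none
Why: Borohydride removes the auxiliary reductively at the exocyclic imide carbonyl but leaves the methyl ester, and the γ-hydroxy ester then lactonises (5-exo-trig transesterification) without touching the stereocentre.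

**Ring C/ring D part**

Step 14
Reactants: 1 1-(5-bromo-2-hydroxy-3-methoxyphenyl)ethanone
Product: 22 1-[2-(benzyloxy)-5-bromo-3-methoxyphenyl]ethanone
Conditions: BnBr, K2CO3, DMF, 60 °C
Reagents that add atoms: benzyl bromide, BrCc1ccccc1
Why: This Williamson etherification protects the phenol, and the benzyl ether withstands every later acid, base and organolithium step.

Step 15
Reactants: 22 benzyl ether ketone
Product: 23 methyl 2-[2-(benzyloxy)-5-bromo-3-methoxyphenyl]acetate
Conditions: PhI(OAc)2, conc. H2SO4, HC(OMe)3, rt → 50 °C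
Reagents that add atoms: trimethyl orthoformate, COC(OC)OC
Why: This is the oxidative 1,2-aryl migration of an aryl methyl ketone with trivalent iodine in orthoformate (the reaction type of step 5), in which the ortho-alkoxy aryl group shifts from the ketal carbon to the iodine-bearing CH2 to give the arylacetate.

Step 16
Reactants: 23 methyl arylacetate
Product: 24 2-[2-(benzyloxy)-5-bromo-3-methoxyphenyl]acetic acid
Conditions: LiOH, THF/MeOH/H2O, rt; then 1 M HCl
Reagents that add atoms: lithium hydroxide, [Li+].[OH-]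
Why: This is the saponification of an unhindered methyl ester in a molecule with no other base-sensitive group.

Step 17
Reactants: 24 arylacetic acid; 16 (S)-4-benzyloxazolidin-2-one
Product: 26 (S)-4-benzyl-3-{2-[2-(benzyloxy)-5-bromo-3-methoxyphenyl]acetyl}oxazolidin-2-one, via mixed anhydride 25 (not isolated)
Conditions: t-BuCOCl, Et3N, THF, −20 °C; then LiCl, 16, −20 °C → rt
Reagents that add atoms: pivaloyl chloride, CC(C)(C)C(=O)Cl (in intermediate 25 only)
Why: The oxazolidinone is acylated through the mixed pivalic anhydride, which is attacked at the less hindered arylacetyl carbonyl.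

Step 18
Reactants: 26 arylacetyl imide; 27 4-(benzyloxy)-3-methoxybenzaldehyde
Product: 29 (S)-4-benzyl-3-{(2R,3S)-2-[2-(benzyloxy)-5-bromo-3-methoxyphenyl]-3-[4-(benzyloxy)-3-methoxyphenyl]-3-hydroxypropanoyl}oxazolidin-2-one, via trimethylsilyl ether 28 (not isolated)
Conditions: MgCl2 (20 mol %), Et3N, Me3SiCl, EtOAc, rt; silica plug; TFA (cat.), MeOH, rt
Reagents that add atoms: chlorotrimethylsilane, C[Si](C)(C)Cl (in intermediate 28 only)
Why: In this magnesium halide-catalysed direct anti-aldol reaction of an N-acyloxazolidinone with an aromatic aldehyde, soft enolisation gives the magnesium-chelated Z-enolate, the aldehyde adds to the face opposite the 4-benzyl group through a boat-like transition state, and silylation releases the catalyst, so that C2 (R, later C8'' S) and C3 (S, C7'') are set together.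

Step 19
Reactants: 29 anti-aldol adduct
Product: 30 (1S,2S)-2-[2-(benzyloxy)-5-bromo-3-methoxyphenyl]-1-[4-(benzyloxy)-3-methoxyphenyl]propane-1,3-diol
Conditions: LiBH4, MeOH (1 equiv), THF, 0 °C
Reagents that add atoms: none
Why: The auxiliary is removed reductively with hydroxyl assistance at a temperature where retro-aldol cleavage and epimerisation of the α-aryl centre should not compete.

Step 20
Reactants: 30 diol
Product: 31 (1S,2S)-bis(tert-butyldimethylsilyl) ether of 30
Conditions: TBSOTf (2.5 equiv), 2,6-lutidine, CH2Cl2, 0 °C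
Reagents that add atoms: tert-butyldimethylsilyl triflate, CC(C)(C)[Si](C)(C)OS(=O)(=O)C(F)(F)F
Why: The silyl triflate protects the primary and the hindered benzylic secondary alcohol in one operation under non-ionising, weakly basic conditions.

Step 21
Reactants: 31 bis-TBS aryl bromide
Product: 33 {4-(benzyloxy)-3-[(1S,2S)-1-[4-(benzyloxy)-3-methoxyphenyl]-1,3-bis(tert-butyldimethylsilyloxy)propan-2-yl]-5-methoxyphenyl}methanol, via aldehyde 32 (not isolated)
Conditions: n-BuLi, THF, −78 °C; DMF; then MeOH, NaBH4, 0 °C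
Reagents that add atoms: N,N-dimethylformamide, CN(C)C=O
Why: This is the same bromine–lithium exchange, formylation and in-flask borohydride reduction as in step 9, and the exchange is faster than benzylic deprotonation of the benzyl ethers.

Step 22
Reactants: 33 benzylic alcohol
Product: 34 the corresponding benzylic bromide
Conditions: CBr4, PPh3, CH2Cl2, 0 °C; used at once
Reagents that add atoms: tetrabromomethane, BrC(Br)(Br)Br
Why: The Appel reaction acts on the only free hydroxyl group under neutral conditions.

**Union and deprotection**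

Step 23
Reactants: 21 (S)-lactone; 34 ring C/ring D benzylic bromide
Product: 35 fully protected (3S,4S)-trans-3,4-dibenzyl lactone
Conditions: 21, LiN(SiMe3)2 (1.1 equiv), THF, −78 °C; then 34, DMPU, −78 → −30 °C
Reagents that add atoms: none
Why: In this kinetic alkylation of a 4-substituted butyrolactone lithium enolate the unhindered benzylic bromide enters anti to the C4 substituent and sets C3 as S (trans), as is usual for dibenzylbutyrolactone lignans.

Step 24
Reactants: 35 protected lactone
Product: 36 ring C and ring D bis-phenol with all four silyl ethers kept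
Conditions: H2 (1 atm), 10 % Pd/C, EtOAc, rt
Reagents that add atoms: none
Why: The two aryl benzyl ethers are hydrogenolysed much faster than the dihydrobenzofuran C2–O bond or the silylated C7''–O bond under neutral conditions.

Step 25
Reactants: 36 tetrasilyl ether
Product: 37 target CNP0186558.3
Conditions: Bu4NF/AcOH (1:1, excess), THF, 0 °C → rt
Reagents that add atoms: none
Why: Buffered fluoride removes all silyl groups without the acid that would cyclise the C7'' carbinol onto the ring C phenol and without the base that would epimerise lactone C3.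

**Compound list**

1 | 1-(5-bromo-2-hydroxy-3-methoxyphenyl)ethanone | CC(=O)c1cc(Br)cc(OC)c1O | starting material
2 | N,N-dimethylformamide dimethyl acetal | COC(OC)N(C)C | starting material
3 | (E)-1-(5-bromo-2-hydroxy-3-methoxyphenyl)-3-(dimethylamino)prop-2-en-1-one | CN(C)/C=C/C(=O)c1cc(Br)cc(OC)c1O | intermediate
4 | 6-bromo-8-methoxy-4H-chromen-4-one | O=c1ccoc2c(OC)cc(Br)cc12 | intermediate
5 | 2-methoxy-4-(4,4,5,5-tetramethyl-1,3,2-dioxaborolan-2-yl)phenol | COc1cc(B2OC(C)(C)C(C)(C)O2)ccc1O | starting material
6 | 2-methoxy-4-(pinacolatoboryl)phenyl methanesulfonate | COc1cc(B2OC(C)(C)C(C)(C)O2)ccc1OS(C)(=O)=O | intermediate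
7 | [3-methoxy-4-(methylsulfonyloxy)phenyl]boronic acid | COc1cc(B(O)O)ccc1OS(C)(=O)=O | intermediate
8 | (R)-6-bromo-8-methoxy-2-[3-methoxy-4-(methylsulfonyloxy)phenyl]chroman-4-one | O=C1C[C@H](c2ccc(OS(C)(=O)=O)c(OC)c2)Oc2c(OC)cc(Br)cc12 | intermediate
9 | methyl (2R,3R)-5-bromo-7-methoxy-2-[3-methoxy-4-(methylsulfonyloxy)phenyl]-2,3-dihydrobenzofuran-3-carboxylate | COC(=O)[C@@H]1c2cc(Br)cc(OC)c2O[C@H]1c1ccc(OS(C)(=O)=O)c(OC)c1 | intermediate
10 | (2R,3S) alcohol, mesylate kept | OC[C@@H]1c2cc(Br)cc(OC)c2O[C@H]1c1ccc(OS(C)(=O)=O)c(OC)c1 | intermediate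
11 | (2R,3S) phenol alcohol | OC[C@@H]1c2cc(Br)cc(OC)c2O[C@H]1c1ccc(O)c(OC)c1 | intermediate
12 | (2R,3S) bis-TIPS aryl bromide | CC(C)[Si](C(C)C)(C(C)C)OC[C@@H]1c2cc(Br)cc(OC)c2O[C@H]1c1ccc(O[Si](C(C)C)(C(C)C)C(C)C)c(OC)c1 | intermediate
13 | (2R,3S) bis-TIPS 5-carbaldehyde | CC(C)[Si](C(C)C)(C(C)C)OC[C@@H]1c2cc(C=O)cc(OC)c2O[C@H]1c1ccc(O[Si](C(C)C)(C(C)C)C(C)C)c(OC)c1 | intermediate
14 | (2R,3S) bis-TIPS 5-(hydroxymethyl) compound | CC(C)[Si](C(C)C)(C(C)C)OC[C@@H]1c2cc(CO)cc(OC)c2O[C@H]1c1ccc(O[Si](C(C)C)(C(C)C)C(C)C)c(OC)c1 | intermediate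
15 | (2R,3S) bis-TIPS 5-(bromomethyl) compound | CC(C)[Si](C(C)C)(C(C)C)OC[C@@H]1c2cc(CBr)cc(OC)c2O[C@H]1c1ccc(O[Si](C(C)C)(C(C)C)C(C)C)c(OC)c1 | intermediate
16 | (S)-4-benzyloxazolidin-2-one | O=C1N[C@@H](Cc2ccccc2)CO1 | starting material
17 | methyl 4-chloro-4-oxobutanoate | COC(=O)CCC(=O)Cl | starting material
18 | methyl 4-[(S)-4-benzyl-2-oxooxazolidin-3-yl]-4-oxobutanoate | COC(=O)CCC(=O)N1[C@@H](Cc2ccccc2)COC1=O | intermediate
19 | (3S)-alkylated succinyl imide | COC(=O)C[C@H](Cc1cc(OC)c2c(c1)[C@@H](CO[Si](C(C)C)(C(C)C)C(C)C)[C@H](c1ccc(O[Si](C(C)C)(C(C)C)C(C)C)c(OC)c1)O2)C(=O)N1[C@@H](Cc2ccccc2)COC1=O | intermediate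
20 | methyl (S)-4-hydroxy-3-(arylmethyl)butanoate | COC(=O)C[C@H](Cc1cc(OC)c2c(c1)[C@@H](CO[Si](C(C)C)(C(C)C)C(C)C)[C@H](c1ccc(O[Si](C(C)C)(C(C)C)C(C)C)c(OC)c1)O2)CO | intermediate
21 | (S)-4-(arylmethyl)dihydrofuran-2(3H)-one | O=C1C[C@H](Cc2cc(OC)c3c(c2)[C@@H](CO[Si](C(C)C)(C(C)C)C(C)C)[C@H](c2ccc(O[Si](C(C)C)(C(C)C)C(C)C)c(OC)c2)O3)CO1 | intermediate
22 | 1-[2-(benzyloxy)-5-bromo-3-methoxyphenyl]ethanone | CC(=O)c1cc(Br)cc(OC)c1OCc1ccccc1 | intermediate
23 | methyl 2-[2-(benzyloxy)-5-bromo-3-methoxyphenyl]acetate | COC(=O)Cc1cc(Br)cc(OC)c1OCc1ccccc1 | intermediate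
24 | 2-[2-(benzyloxy)-5-bromo-3-methoxyphenyl]acetic acid | OC(=O)Cc1cc(Br)cc(OC)c1OCc1ccccc1 | intermediate
25 | arylacetic pivalic anhydride | CC(C)(C)C(=O)OC(=O)Cc1cc(Br)cc(OC)c1OCc1ccccc1 | intermediate
26 | (S)-4-benzyl-3-(arylacetyl)oxazolidin-2-one | O=C(Cc1cc(Br)cc(OC)c1OCc1ccccc1)N1[C@@H](Cc2ccccc2)COC1=O | intermediate
27 | 4-(benzyloxy)-3-methoxybenzaldehyde | COc1cc(C=O)ccc1OCc1ccccc1 | starting material
28 | (2R,3S) anti-aldol trimethylsilyl ether | COc1cc([C@@H](O[Si](C)(C)C)[C@H](C(=O)N2[C@@H](Cc3ccccc3)COC2=O)c2cc(Br)cc(OC)c2OCc2ccccc2)ccc1OCc1ccccc1 | intermediate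
29 | (2R,3S) anti-aldol adduct | COc1cc([C@@H](O)[C@H](C(=O)N2[C@@H](Cc3ccccc3)COC2=O)c2cc(Br)cc(OC)c2OCc2ccccc2)ccc1OCc1ccccc1 | intermediate
30 | (1S,2S)-1,2-diarylpropane-1,3-diol | COc1cc([C@@H](O)[C@H](CO)c2cc(Br)cc(OC)c2OCc2ccccc2)ccc1OCc1ccccc1 | intermediate
31 | (1S,2S) bis-TBS aryl bromide | COc1cc([C@@H](O[Si](C)(C)C(C)(C)C)[C@H](CO[Si](C)(C)C(C)(C)C)c2cc(Br)cc(OC)c2OCc2ccccc2)ccc1OCc1ccccc1 | intermediate
32 | (1S,2S) bis-TBS aldehyde | COc1cc([C@@H](O[Si](C)(C)C(C)(C)C)[C@H](CO[Si](C)(C)C(C)(C)C)c2cc(C=O)cc(OC)c2OCc2ccccc2)ccc1OCc1ccccc1 | intermediate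
33 | (1S,2S) bis-TBS benzylic alcohol | COc1cc([C@@H](O[Si](C)(C)C(C)(C)C)[C@H](CO[Si](C)(C)C(C)(C)C)c2cc(CO)cc(OC)c2OCc2ccccc2)ccc1OCc1ccccc1 | intermediate
34 | (1S,2S) bis-TBS benzylic bromide | COc1cc([C@@H](O[Si](C)(C)C(C)(C)C)[C@H](CO[Si](C)(C)C(C)(C)C)c2cc(CBr)cc(OC)c2OCc2ccccc2)ccc1OCc1ccccc1 | intermediate
35 | fully protected (3S,4S)-lactone | COc1cc([C@@H](O[Si](C)(C)C(C)(C)C)[C@H](CO[Si](C)(C)C(C)(C)C)c2cc(C[C@@H]3C(=O)OC[C@H]3Cc3cc(OC)c4c(c3)[C@@H](CO[Si](C(C)C)(C(C)C)C(C)C)[C@H](c3ccc(O[Si](C(C)C)(C(C)C)C(C)C)c(OC)c3)O4)cc(OC)c2OCc2ccccc2)ccc1OCc1ccccc1 | intermediate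
36 | debenzylated tetrasilyl ether | COc1cc([C@@H](O[Si](C)(C)C(C)(C)C)[C@H](CO[Si](C)(C)C(C)(C)C)c2cc(C[C@@H]3C(=O)OC[C@H]3Cc3cc(OC)c4c(c3)[C@@H](CO[Si](C(C)C)(C(C)C)C(C)C)[C@H](c3ccc(O[Si](C(C)C)(C(C)C)C(C)C)c(OC)c3)O4)cc(OC)c2O)ccc1O | intermediate
37 | CNP0186558.3 | COc1cc([C@@H](O)[C@H](CO)c2cc(C[C@@H]3C(=O)OC[C@H]3Cc3cc(OC)c4c(c3)[C@@H](CO)[C@H](c3ccc(O)c(OC)c3)O4)cc(OC)c2O)ccc1O | target

**Step count.** The route has 25 steps in total. The longest linear sequence is 14 steps (steps 2–10, 12, 13, 23–25).

**Steps most likely to fail**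

1. **Step 5.**
   - Risk: ring A may shift from C2 to C3, or the ring may simply be dehydrogenated, instead of C4a migrating. Acid-induced opening at C2 could also erode the optical purity.
   - Fallback: it sets out from diol 30 and comes back at 11, closing the furan ring by C–O bond formation instead of contraction.
     - Stirring 30 in TFA/thioanisole (0 °C → rt) should cleave both aryl benzyl ethers by push–pull acidolysis without touching the aryl bromide. This gives (1S,2S)-2-(5-bromo-2-hydroxy-3-methoxyphenyl)-1-(4-hydroxy-3-methoxyphenyl)propane-1,3-diol F1.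
     - In the same acid the p-hydroxybenzylic carbinol ionises, and the neighbouring phenol adds to that carbon anti to the CH2OH group.
     - The aryl-bearing stereocentre, which has the same spatial arrangement as C3 of 11, therefore fixes the trans-(2R,3S) product on its own.
     - A short K2CO3/MeOH treatment removes any trifluoroacetate.

2. **Step 18.**
   - Risk: the addition may be slow or reversible and the anti selectivity poor, because the arylacetyl enolate is more stabilised and more hindered than simple acyl enolates.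
   - Fallback: it sets out from acid 24 and comes back at 30. The relative configuration comes from substrate control and the absolute configuration from resolution.
     - Double deprotonation of 24 with i-PrMgCl (2 equiv, THF, 0 °C) gives the magnesium enediolate.
     - The enediolate adds to 27 through a chair transition state with both aryl groups equatorial (Ivanov reaction), giving the anti hydroxy acid as a racemate.
     - Chromatography on a chiral stationary phase separates (2R,3S)-2-[2-(benzyloxy)-5-bromo-3-methoxyphenyl]-3-[4-(benzyloxy)-3-methoxyphenyl]-3-hydroxypropanoic acid F2 from its (2S,3R) mirror image F3.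
     - BH3·THF reduces F2 to 30.

3. **Step 4.**
   - Risk: insertion may be sluggish or facial selectivity low with this chromone, and the boronic acid may suffer protodeboronation.
   - Fallback: it sets out from 1 and comes back at 8.
     - Vanillin is mesylated (MsCl, Et3N) to 4-formyl-2-methoxyphenyl methanesulfonate F4.
     - Acid-catalysed Claisen–Schmidt condensation with 1 (HCl from SOCl2 in EtOH) gives the (E)-2'-hydroxychalcone F5.
     - NaOAc in refluxing EtOH closes F5 by oxa-Michael addition to the racemic flavanone F6.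
     - Kinetic resolution follows by Noyori–Ikariya transfer hydrogenation with RuCl(p-cymene)[(S,S)-TsDPEN] and HCO2H/Et3N, stopped near half conversion. It should reduce the (S)-enantiomer to the cis-(2S,4S)-flavan-4-ol F7 and leave (R)-8, which is separated by chromatography.

**Further compounds**

F1 | step 5 | (1S,2S)-2-(5-bromo-2-hydroxy-3-methoxyphenyl)-1-(4-hydroxy-3-methoxyphenyl)propane-1,3-diol | COc1cc([C@@H](O)[C@H](CO)c2cc(Br)cc(OC)c2O)ccc1O
F2 | step 18 | (2R,3S)-2-[2-(benzyloxy)-5-bromo-3-methoxyphenyl]-3-[4-(benzyloxy)-3-methoxyphenyl]-3-hydroxypropanoic acid | COc1cc([C@@H](O)[C@H](C(=O)O)c2cc(Br)cc(OC)c2OCc2ccccc2)ccc1OCc1ccccc1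
F3 | step 18 | (2S,3R) mirror image of F2 | COc1cc([C@H](O)[C@@H](C(=O)O)c2cc(Br)cc(OC)c2OCc2ccccc2)ccc1OCc1ccccc1
F4 | step 4 | 4-formyl-2-methoxyphenyl methanesulfonate | COc1cc(C=O)ccc1OS(C)(=O)=O
F5 | step 4 | (E)-1-(5-bromo-2-hydroxy-3-methoxyphenyl)-3-[3-methoxy-4-(methylsulfonyloxy)phenyl]prop-2-en-1-one | COc1cc(/C=C/C(=O)c2cc(Br)cc(OC)c2O)ccc1OS(C)(=O)=O
F6 | step 4 | racemic 6-bromo-8-methoxy-2-[3-methoxy-4-(methylsulfonyloxy)phenyl]chroman-4-one | O=C1CC(c2ccc(OS(C)(=O)=O)c(OC)c2)Oc2c(OC)cc(Br)cc12
F7 | step 4 | (2S,4S)-6-bromo-8-methoxy-2-[3-methoxy-4-(methylsulfonyloxy)phenyl]chroman-4-ol | O[C@H]1C[C@@H](c2ccc(OS(C)(=O)=O)c(OC)c2)Oc2c(OC)cc(Br)cc12
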